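Atom labels O1 and C2–C7 and ring letters A–D refer to the target throughout and are kept for every intermediate. Compounds are numbered as in the steps: 1, 3 starting materials; 2 benzylated ketone; 4 aldol adduct; 5 chalcone; 6 racemic cyclobutane; 7 resolved cyclobutane; 8 bis-ketal; 9 mono-ketal; 10 hemiketal; 11 protected hydroxy ketone; 12 target.

## Analysis of the target

The target is an oxolane: O1, C2 (ring B, 4-hydroxyphenyl), C3 (bearing ketone carbon C6 and ring A, 2,4-dihydroxyphenyl), C4 (bearing carbinol carbon C7 and ring D, 4-hydroxyphenyl) and C5 (ring C, 2,4-dihydroxyphenyl). All five stereocentres (C2, C3, C4, C5, C7) are R. On the ring, ring B is trans to the aroyl group on C3, the C3 and C4 side chains are cis, and ring C is cis to the C4 side chain, so it sits on the crowded face. Because the C3 and C4 branches are cis, the C7 hydroxyl can reach C6. The molecule is therefore the open form of a cis-fused 3,7-dioxabicyclo[3.3.0]octane in which rings B and D are exo and ring C is endo. C2, C5 and C7 are benzylic carbons that carry oxygen and ortho/para-hydroxylated aryl groups; they ionise under acid (C5 would drift to the exo epimer) and are open to hydrogenolysis. C3–H is α to the ketone and β to O1, so base threatens epimerisation and retro-oxa-Michael opening, and six free phenols are easily oxidised. The difficulty is five contiguous stereocentres in a skeleton that is almost C2-symmetric but not quite: C5 is an ether carbon carrying H, C6 is a ketone. The strategy rests on one feature. The units C6–C3–C2 (rings A, B) and C5–C4–C7 (rings C, D) are two identical 2′,4′,4-trioxygenated chalcones joined α to α through C3–C4, and their β-carbons C2 and C7 each hold oxygen where the head-to-head [2+2] dimer of that chalcone would hold a C2–C7 bond.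

## Retrosynthetic reasoning

12 from 11. The six phenolic O–H bonds are traced back to O-benzyl bonds. Benzyl is chosen rather than methyl because no reagent that cleaves six aryl methyl ethers would spare the three benzylic C–O bonds and the β-alkoxy ketone. Benzyl ethers survive base, light, the anode and Lewis acid and leave under neutral hydrogenolysis.

11 from 9 (through 10). The C7 hydroxyl is reconnected to C6, turning the ketone and alcohol into one cyclic mixed ketal. This masks both groups, locks the C3/C4 cis relation in a cis-fused bicycle and gives the molecule a convex and a concave face. Forward, a mild hydrolysis must open this ketal without ionising the benzylic ethers.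

9 from 8. The C5–H bond is exchanged for a C5–O bond, which restores C2 symmetry: in 8 both carbonyl-derived carbons are ketals. The cut is made here because the endo position of ring C is exactly what hydride delivery to the convex face of the bicyclic oxocarbenium ion gives. Forward, one hydride must be delivered to one of two homotopic ketals.

8 from 7 (key disconnection). The O1–C2 and O–C7 bonds are cut, the two ketal alkoxy groups are removed to restore the C5 and C6 ketones, and C2 is joined to C7. This gives cyclobutane 7. C2 and C7 are both electron-rich benzylic carbons, so the bond between them is the one an oxidant would break, and each lies five atoms from the carbonyl oxygen of the other half. The gain is that every carbon and the C3/C4 configuration come from one symmetric dimer. Forward, the oxidation must break only C2–C7, both cations must be captured internally, and both aryl groups must end up exo.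

7 from 6. No earlier step creates absolute configuration, so the enantiomers are separated here, at the first chiral compound and before the costly steps. The diketone has no acidic or basic handle, so the separation is chromatographic.

6 from 5. Cutting C3–C4 and C2–C7 gives two identical chalcone molecules. The forward photodimerisation has to be head to head and all-trans. The trans relation of the two aroyl groups is the only element the key step reads, and it is the thermodynamic one at enolisable centres.

5 from 2 and 3 (through 4). The Cα=Cβ bond is cut by aldol condensation logic into a methyl ketone and an aryl aldehyde.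

2 from 1. The two O-benzyl bonds are cut to a commercial dihydroxy ketone; 3 is bought already benzylated.

## Alternatives that were turned down

Alternative 1: The aryl–carbon bonds at C5 and C6 are cut first, leaving dilactone A2 (4,8-bis(4-hydroxyphenyl)-3,7-dioxabicyclo[3.3.0]octane-2,6-dione). A2 is then taken apart at C3–C4, O1–C2 and O–C7 into two molecules of p-coumaric acid A1.
- Forward step: a one-electron oxidant turns A1 into phenoxyl radicals that couple at C3–C4; each carboxyl group then adds to the quinone methide carbon of the other half and closes two cis-fused lactones.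
- For it: one step from a cheap acid, no protecting groups, a documented biomimetic reaction type, and the correct relative configuration at C2, C3, C4 and C7 with both aryl groups exo. On precedent and hardware it is stronger than the chosen route.
- Against it: C5 and C6 arrive as lactone carbonyls without rings A and C. Each lactone must accept exactly one aryl-metal nucleophile, and the bridgehead protons are acidic with an acyloxy leaving group in the β-position, so ring opening by elimination and double addition compete. A1 lacks the ortho substituent that makes this coupling clean, A2 is racemic, and after arylation the same desymmetrisation as in the chosen route still has to be done.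
- Comparison: the chosen strategy offers the complete carbon skeleton with rings A and C already on C5 and C6 at the right oxidation level, because the chalcone carries them.

Alternative 2: The oxolane is cut at C2–C3 and C4–C5, and ring A is cut from C6. This leads to cis-oxirane A3, butenolide A4 ((R)-5-(4-methoxyphenyl)furan-2(5H)-one) and cycloadduct A5.
- Forward step: thermal conrotatory C–C opening of A3 gives a carbonyl ylide with one aryl group turned in and one out. It adds across the C3=C4 bond of A4 anti to the γ-aryl group and closes the oxolane with ring B exo, ring C endo and ring D exo. Addition of a ring A aryl-metal to the lactone carbonyl C6 would then give the hydroxy ketone directly.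
- For it: the shortest route, four ring stereocentres in one step, absolute configuration from A4 without resolution, and no symmetric intermediate and hence no statistical step. On step economy it is stronger than the chosen route.
- Against it: which ylide carbon bonds to C3 rests only on a modest electronic difference between two aryl-substituted termini. The endo/exo orientation of the unsymmetrical ylide is not controlled and is coupled to that regiochemistry, so four isomers are possible and none can be corrected afterwards. The temperatures needed for oxirane opening let the ylide geometry equilibrate, and they let A4 racemise through its proton at C7, which is benzylic and vinylogously acidic. The aryl-metal addition must also spare two aryl sulfonates.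
- Comparison: the chosen strategy draws every relative configuration from a thermodynamic preference (all-trans cyclobutane, exo cyclisation) or from convex-face attack.

Alternative 3: Only C3–C4 is cut, after the C2 and C7 oxygens are tied through a diisopropylsilylene. The precursor is bis(enol silane) A6 and the product is the seven-membered dioxasilepane A7.
- Forward step: one-electron oxidation of one enol silane of A6, addition to the other and loss of the silyl groups form C3–C4. Removing the tether from A7 would give the diketo diol that closes to the bis-lactol counterpart of 8.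
- For it: C2 and C7 come from an asymmetric aldol reaction, so no material is lost to resolution, and oxidative coupling of enol silanes is an established bond formation. On both points it is stronger than the chosen route.
- Against it: the sequence is longer (two enantioselective aldol reactions, tethering, double enol silane formation, coupling, untethering). β-Silyloxy ketones of this benzylic type are prone to retro-aldol cleavage and to elimination back to the chalcone during enolisation. The coupling must set C3 and C4 trans to both neighbours in a seven-membered ring, where selectivity is uncertain. The electron-rich rings compete for the oxidant, and the desymmetrisation problem is unchanged.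
- Comparison: the chosen strategy reaches the same oxidation pattern in five steps from two building blocks, the chalcone being the stable dehydrated form of that aldol; it forms C3–C4 by a dimerisation with no elimination-prone intermediate and lets thermodynamics set the relative configuration.

Key step: step 5

Remarks on the chemistry:
- The ketal centres of 8 may form as epimers; all ionise to the same oxocarbenium ions, and 8 is drawn as the convex-face product (methoxy exo).
- Compound 11 and the target can equilibrate with their cyclic hemiketals; both are written in the open form in which the target is drawn.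

## Steps

Step 1
Reactants: 1 2′,4′-dihydroxyacetophenone
Product: 2 1-[2,4-bis(benzyloxy)phenyl]ethan-1-one
Conditions: BnBr (2.5 equiv), K2CO3 (3 equiv), KI (10 mol %), DMF, 70 °C
Reagents that add atoms: benzyl bromide, BrCc1ccccc1
Why: Williamson ether synthesis; the 4-hydroxyl reacts first and the hydrogen-bonded 2-hydroxyl follows in the polar solvent with heat and iodide catalysis.

Step 2
Reactants: 2 1-[2,4-bis(benzyloxy)phenyl]ethan-1-one; 3 4-(benzyloxy)benzaldehyde
Product: 5 (E)-1-[2,4-bis(benzyloxy)phenyl]-3-[4-(benzyloxy)phenyl]prop-2-en-1-one, via racemic β-hydroxy ketone 4 (not isolated)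
Conditions: KOH (aq.), EtOH/THF, rt
Reagents that add atoms: none
Why: Claisen–Schmidt condensation; the aldehyde has no α-hydrogen, and E1cB dehydration of aldol adduct 4 gives the conjugated E-enone, which precipitates.

Step 3
Reactants: 5 (E)-1-[2,4-bis(benzyloxy)phenyl]-3-[4-(benzyloxy)phenyl]prop-2-en-1-one (two molecules)
Product: 6 racemic all-trans {3,4-bis[4-(benzyloxy)phenyl]cyclobutane-1,2-diyl}bis{[2,4-bis(benzyloxy)phenyl]methanone} (head-to-head dimer; relative configuration 1S*,2S*,3R*,4R*)
Conditions: fac-Ir(ppy)3 (1 mol %), degassed DMF (0.3 M), 450 nm LEDs, rt; then DBU (20 mol %), rt; crystallisation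
Reagents that add atoms: none
Why: Triplet-sensitised [2+2] photodimerisation of a chalcone; the triplet enone adds stepwise to a ground-state molecule through a freely rotating 1,4-biradical, which should favour the head-to-head dimer with all four substituents trans. DBU then equilibrates the enolisable C3 and C4 so that any cis-aroyl epimer converges on the trans,trans minimum. The four stereocentres are set only relative to each other, and the product is racemic.

Step 4
Reactants: 6 racemic all-trans cyclobutane
Product: 7 {(1S,2S,3R,4R)-3,4-bis[4-(benzyloxy)phenyl]cyclobutane-1,2-diyl}bis{[2,4-bis(benzyloxy)phenyl]methanone}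
Conditions: preparative chiral SFC, amylose tris(3,5-dimethylphenylcarbamate) phase, CO2/i-PrOH–CH2Cl2; mirror-image fraction set aside
Reagents that add atoms: none
Why: Resolution on a chiral stationary phase; the rigid C2-symmetric diketone has no handle for salt formation but offers aryl faces and two carbonyl acceptors to the carbamate selector. The absolute configuration is to be assigned by anomalous-dispersion X-ray diffraction or ECD before scale-up. The C3 and C4 centres fixed here reach the target unchanged.

Step 5
Reactants: 7 {(1S,2S,3R,4R)-3,4-bis[4-(benzyloxy)phenyl]cyclobutane-1,2-diyl}bis{[2,4-bis(benzyloxy)phenyl]methanone}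
Product: 8 (1R,2R,4R,5R,6R,8R)-2,6-bis[4-(benzyloxy)phenyl]-4,8-bis[2,4-bis(benzyloxy)phenyl]-4,8-dimethoxy-3,7-dioxabicyclo[3.3.0]octane (cis-fused; 4-(benzyloxy)phenyl groups exo; methoxy groups exo)
Conditions: undivided cell, graphite anode, Pt cathode, constant current, 2.2 F per mol, n-Bu4NBF4 (0.1 M), 2,6-lutidine (2 equiv), CH2Cl2/MeOH (4:1), 0 °C; filtration through basic alumina
Reagents that add atoms: methanol, CO
Why: Proposed new method: loss of one electron at the anode from a 4-(benzyloxy)phenyl ring gives a radical cation in which the strained C2–C7 bond between the two aryl-bearing carbons is the weakest σ-bond and breaks to a 4-alkoxybenzylic cation and a benzylic radical, as in the known radical-cation ring opening of 1,2-diarylcyclobutanes with solvent capture and the anodic 1,3-dioxygenation of arylcyclopropanes, the new element being capture of both termini by internal ketone oxygens. After rotation of about 120° around the untouched C3–C4 bond, the carbonyl oxygen of the aroyl group on C4 lies five atoms from cationic C2 and adds through its in-plane lone pair (5-exo-trig at the benzylic cation), closing the first oxolane as an oxocarbenium ion stabilised by the 2,4-bis(benzyloxy)phenyl ring, which methanol converts into the methyl ketal. The benzylic radical left at C7 is oxidised at once at the same potential and is captured in the same 5-exo mode by the aroyl oxygen on C3, followed by the second methanol addition, so that two electrons per molecule are consumed and hydrogen is evolved at the cathode. C3 and C4 are spectators: their trans-diaroyl relation in 7 becomes the cis ring fusion after the bond rotation, the only fusion a bicyclo[3.3.0] skeleton allows. C2 and C7 are re-formed from planar cations and take the aryl group exo, trans to the substituent on the neighbouring bridgehead (1,2-induction by C3 and C4, which is also the thermodynamic preference), so their configuration does not depend on that in 7. C5 and C6 are set by methanol attack on the convex face of each oxocarbenium ion (methoxy exo), but their configuration is of no consequence because both centres are ionised again later. The step needs internal O-capture to outrun fragmentation of C3–C4 to two chalcone units, capture of the cations by solvent and cleavage of the C2–C3 bond; the short tether, the poor stability of an acyl-substituted alkene radical cation, the sharing of the positive hole by the two aryl groups across C2–C7 and methanol kept as the minor co-solvent are expected to secure this. Charge is limited to slightly more than 2 F per mol because the resorcinol-type rings of 8 are no longer deactivated by a carbonyl group.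

Step 6
Reactants: 8 C2-symmetric bis(methyl ketal)
Product: 9 (1S,2R,4R,5R,6R,8R)-2,6-bis[4-(benzyloxy)phenyl]-4,8-bis[2,4-bis(benzyloxy)phenyl]-4-methoxy-3,7-dioxabicyclo[3.3.0]octane (8 with the methoxy group on C5 replaced by exo hydrogen; ring C endo)
Conditions: Et3SiH (1.0 equiv), BF3·OEt2 (0.3 equiv), CH2Cl2, −78 °C; aq. NaHCO3; recovered 8 recycled
Reagents that add atoms: none
Why: Ionic hydrogenation of a cyclic ketal; the two ketals are homotopic, so ionisation of either gives the same oxocarbenium ion, and the silane is the limiting reagent. Hydride adds to the convex face of the cis-fused bicycle, placing hydrogen exo and ring C endo, which sets C5 as R. The low temperature and substoichiometric Lewis acid keep the new, less stable endo benzylic ether from re-ionising.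

Step 7
Reactants: 9 mono(methyl ketal)
Product: 11 [2,4-bis(benzyloxy)phenyl][(2R,3R,4R,5R)-5-[2,4-bis(benzyloxy)phenyl]-4-[(R)-[4-(benzyloxy)phenyl](hydroxy)methyl]-2-[4-(benzyloxy)phenyl]oxolan-3-yl]methanone, via cyclic hemiketal 10 (not isolated)
Conditions: PPTS (0.2 equiv), acetone/H2O (10:1), rt
Reagents that add atoms: water, O
Why: Acid-catalysed ketal hydrolysis; the ketal carbon, flanked by oxygen and an electron-rich aryl group, ionises far faster than any benzylic ether, so C2, C5 and C7 keep their configuration. Hemiketal 10 opens to the ketone conjugated with the dialkoxyphenyl ring, and no stereocentre is formed or touched.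

Step 8
Reactants: 11 hexabenzyl hydroxy ketone
Product: 12 (2,4-dihydroxyphenyl)[(2R,3R,4R,5R)-5-(2,4-dihydroxyphenyl)-4-[(R)-hydroxy(4-hydroxyphenyl)methyl]-2-(4-hydroxyphenyl)oxolan-3-yl]methanone
Conditions: H2 (1 atm), Pd(OH)2/C, THF/MeOH, rt, stopped after uptake of 6 equiv
Reagents that add atoms: none
Why: Hydrogenolysis of aryl benzyl ethers; in neutral medium this is much faster than cleavage of the benzylic alcohol or the ring benzylic ethers. The ketone, chelated by the liberated 2-hydroxyl, is not reduced and holds the product in the open form.

## Compound list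

1 | 2′,4′-dihydroxyacetophenone | CC(=O)c1ccc(O)cc1O | starting material
2 | 1-[2,4-bis(benzyloxy)phenyl]ethan-1-one | CC(=O)c1ccc(OCc2ccccc2)cc1OCc1ccccc1 | intermediate
3 | 4-(benzyloxy)benzaldehyde | O=Cc1ccc(OCc2ccccc2)cc1 | starting material
4 | racemic 1-[2,4-bis(benzyloxy)phenyl]-3-[4-(benzyloxy)phenyl]-3-hydroxypropan-1-one (not isolated) | O=C(CC(O)c1ccc(OCc2ccccc2)cc1)c1ccc(OCc2ccccc2)cc1OCc1ccccc1 | intermediate
5 | (E)-1-[2,4-bis(benzyloxy)phenyl]-3-[4-(benzyloxy)phenyl]prop-2-en-1-one | O=C(/C=C/c1ccc(OCc2ccccc2)cc1)c1ccc(OCc2ccccc2)cc1OCc1ccccc1 | intermediate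
6 | racemic all-trans {3,4-bis[4-(benzyloxy)phenyl]cyclobutane-1,2-diyl}bis{[2,4-bis(benzyloxy)phenyl]methanone} (SMILES shows one enantiomer of the racemate) | O=C(c1ccc(OCc2ccccc2)cc1OCc1ccccc1)[C@@H]1[C@@H](C(=O)c2ccc(OCc3ccccc3)cc2OCc2ccccc2)[C@H](c2ccc(OCc3ccccc3)cc2)[C@H]1c1ccc(OCc2ccccc2)cc1 | intermediate
7 | {(1S,2S,3R,4R)-3,4-bis[4-(benzyloxy)phenyl]cyclobutane-1,2-diyl}bis{[2,4-bis(benzyloxy)phenyl]methanone} | O=C(c1ccc(OCc2ccccc2)cc1OCc1ccccc1)[C@@H]1[C@@H](C(=O)c2ccc(OCc3ccccc3)cc2OCc2ccccc2)[C@H](c2ccc(OCc3ccccc3)cc2)[C@H]1c1ccc(OCc2ccccc2)cc1 | intermediate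
8 | (1R,2R,4R,5R,6R,8R)-2,6-bis[4-(benzyloxy)phenyl]-4,8-bis[2,4-bis(benzyloxy)phenyl]-4,8-dimethoxy-3,7-dioxabicyclo[3.3.0]octane | CO[C@]3(c2ccc(OCc4ccccc4)cc2OCc2ccccc2)[C@@H]1[C@H]([C@@H](O3)c2ccc(OCc4ccccc4)cc2)[C@](OC)(c2ccc(OCc4ccccc4)cc2OCc2ccccc2)O[C@H]1c1ccc(OCc2ccccc2)cc1 | intermediate
9 | (1S,2R,4R,5R,6R,8R)-2,6-bis[4-(benzyloxy)phenyl]-4,8-bis[2,4-bis(benzyloxy)phenyl]-4-methoxy-3,7-dioxabicyclo[3.3.0]octane | CO[C@]3(c2ccc(OCc4ccccc4)cc2OCc2ccccc2)[C@@H]1[C@H]([C@@H](O3)c2ccc(OCc4ccccc4)cc2)[C@H](c2ccc(OCc4ccccc4)cc2OCc2ccccc2)O[C@H]1c1ccc(OCc2ccccc2)cc1 | intermediate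
10 | cyclic hemiketal of 11 (9 with OH in place of OMe; drawn as the exo-hydroxy anomer, anomers interconvert; not isolated) | O[C@]3(c2ccc(OCc4ccccc4)cc2OCc2ccccc2)[C@@H]1[C@H]([C@@H](O3)c2ccc(OCc4ccccc4)cc2)[C@H](c2ccc(OCc4ccccc4)cc2OCc2ccccc2)O[C@H]1c1ccc(OCc2ccccc2)cc1 | intermediate
11 | [2,4-bis(benzyloxy)phenyl][(2R,3R,4R,5R)-5-[2,4-bis(benzyloxy)phenyl]-4-[(R)-[4-(benzyloxy)phenyl](hydroxy)methyl]-2-[4-(benzyloxy)phenyl]oxolan-3-yl]methanone | O=C(c1ccc(OCc2ccccc2)cc1OCc1ccccc1)[C@@H]1[C@H]([C@@H](O)c2ccc(OCc3ccccc3)cc2)[C@H](c2ccc(OCc3ccccc3)cc2OCc2ccccc2)O[C@H]1c1ccc(OCc2ccccc2)cc1 | intermediate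
12 | (2,4-dihydroxyphenyl)[(2R,3R,4R,5R)-5-(2,4-dihydroxyphenyl)-4-[(R)-hydroxy(4-hydroxyphenyl)methyl]-2-(4-hydroxyphenyl)oxolan-3-yl]methanone (CNP0244141.1) | O=C(c1ccc(O)cc1O)[C@@H]1[C@H]([C@@H](O)c2ccc(O)cc2)[C@H](c2ccc(O)cc2O)O[C@H]1c1ccc(O)cc1 | target

Total step count: 8. Longest linear sequence: 8 steps (1 → 2 → 5 → 6 → 7 → 8 → 9 → 11 → 12); aldehyde 3 enters in step 2.

## Steps least certain to work

Step 5 (key step, proposed new method).
- What may go wrong: fragmentation of the ring-opened radical cation across C3–C4 back to two chalcone units before the carbonyl oxygen arrives; interception of the benzylic cations by solvent to give open-chain benzylic methyl ethers; cleavage of the aryl/aroyl bond C2–C3 instead of C2–C7; over-oxidation of the product, whose resorcinol-type rings become more electron-rich once the carbonyl groups are gone; and oxidative loss of benzyl groups from the aryl ether radical cations.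
- Fallback with known reactions only, from chalcone 5, returning at 8 with the absolute configuration already set, so that steps 3 and 4 are not needed. Juliá–Colonna epoxidation of 5 (poly-L-leucine expected to give the required sense, urea·H2O2, DBU, THF) should give [(2R,3S)-3-[4-(benzyloxy)phenyl]oxiran-2-yl][2,4-bis(benzyloxy)phenyl]methanone F1. Reductive opening at the α-carbon ((PhSe)2, NaBH4, AcOH, EtOH) gives (R)-1-[2,4-bis(benzyloxy)phenyl]-3-[4-(benzyloxy)phenyl]-3-hydroxypropan-1-one F2, which fixes C2 and C7. TBSCl/imidazole gives its tert-butyldimethylsilyl ether F3. Oxidative homocoupling of the lithium enolate (LiN(i-Pr)2, THF, −78 °C, then CuCl2) forms C3–C4, and the C2-symmetric (2R,3R)-2,3-bis{(R)-[4-(benzyloxy)phenyl][(tert-butyldimethylsilyl)oxy]methyl}-1,4-bis[2,4-bis(benzyloxy)phenyl]butane-1,4-dione F4 is separated from its diastereomers. TBAF/AcOH releases the diketo diol (2R,3R)-2,3-bis{(R)-[4-(benzyloxy)phenyl](hydroxy)methyl}-1,4-bis[2,4-bis(benzyloxy)phenyl]butane-1,4-dione F5, which closes to the bis-lactol and is converted with PPTS and HC(OMe)3 in MeOH into 8. The price is length and a coupling that is not expected to be diastereoselective.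

Step 3 (photodimerisation).
- What may go wrong: sensitised E/Z isomerisation consuming light without productive dimerisation, and formation of head-to-tail or cis-diaryl dimers. Base equilibration cannot correct these because only C3 and C4 are enolisable.
- Fallback from aldehyde 3, returning at 6. Wittig olefination of 3 with Ph3P=CHCO2Me gives methyl (E)-3-[4-(benzyloxy)phenyl]prop-2-enoate F6. Its sensitised [2+2] dimerisation ([Ir{dF(CF3)ppy}2(dtbbpy)]PF6, 450 nm), an established entry to all-trans head-to-head diesters, should give racemic dimethyl all-trans-3,4-bis[4-(benzyloxy)phenyl]cyclobutane-1,2-dicarboxylate F7, purified by crystallisation. MeNHOMe·HCl/i-PrMgCl converts F7 into racemic all-trans-3,4-bis[4-(benzyloxy)phenyl]-N,N′-dimethoxy-N,N′-dimethylcyclobutane-1,2-dicarboxamide F8. Addition of the aryllithium made from 1-bromo-2,4-bis(benzyloxy)benzene F9 and n-BuLi to F8 gives 6.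

Step 6 (mono-reduction).
- What may go wrong: the two ketals react independently, so over-reduction of both ketals and incomplete conversion limit the amount of 9 to a statistical share. Lewis-acid re-ionisation of the new benzylic ether at C5 could also epimerise ring C to the exo position.
- Fallback from 8, returning at 11 and bypassing 9 and 10. Excess Et3SiH/BF3·OEt2 reduces both ketals from the convex face to the C2-symmetric diether (1R,2R,4R,5R,6R,8R)-2,6-bis[4-(benzyloxy)phenyl]-4,8-bis[2,4-bis(benzyloxy)phenyl]-3,7-dioxabicyclo[3.3.0]octane F10; this is also the over-reduction product of step 6, so that material is not lost. One of its two homotopic C–H bonds at the 2,4-bis(benzyloxy)benzylic ether carbons is then oxidised with DDQ (1 equiv) in wet CH2Cl2: hydride abstraction to the oxocarbenium ion, hydration and ring opening give 11. The ketone formed deactivates its own ring and unreacted F10 is recovered. This does not remove the statistical factor; it moves it to a step with a single, robust, recoverable substrate.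

Step 8 (global debenzylation).
- What may go wrong: hydrogenolytic loss of the benzylic hydroxyl at C7 or opening of the ring at the benzylic C2–O1 or C5–O1 bonds once the phenols are free, and slow reduction of the ketone.
- Fallback from 9, returning at 12. The hydrogenolysis (H2, Pd(OH)2/C) is carried out on 9, in which the C7 oxygen is still part of the bicycle and C6 is masked, to give the hexaphenol mixed ketal (1S,2R,4R,5R,6R,8R)-4,8-bis(2,4-dihydroxyphenyl)-2,6-bis(4-hydroxyphenyl)-4-methoxy-3,7-dioxabicyclo[3.3.0]octane F11. Very mild aqueous acid (AcOH/H2O/THF, rt) then releases the ketone and the C7 hydroxyl, so the last step is a hydrolysis and the free benzylic alcohol and ketone never meet the catalyst.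

## Further compounds

F1 | step 5 | [(2R,3S)-3-[4-(benzyloxy)phenyl]oxiran-2-yl][2,4-bis(benzyloxy)phenyl]methanone | O=C([C@@H]1O[C@H]1c1ccc(OCc2ccccc2)cc1)c1ccc(OCc2ccccc2)cc1OCc1ccccc1
F2 | step 5 | (R)-1-[2,4-bis(benzyloxy)phenyl]-3-[4-(benzyloxy)phenyl]-3-hydroxypropan-1-one | O=C(C[C@@H](O)c1ccc(OCc2ccccc2)cc1)c1ccc(OCc2ccccc2)cc1OCc1ccccc1
F3 | step 5 | (R)-1-[2,4-bis(benzyloxy)phenyl]-3-[4-(benzyloxy)phenyl]-3-[(tert-butyldimethylsilyl)oxy]propan-1-one | O=C(C[C@@H](O[Si](C)(C)C(C)(C)C)c1ccc(OCc2ccccc2)cc1)c1ccc(OCc2ccccc2)cc1OCc1ccccc1
F4 | step 5 | (2R,3R)-2,3-bis{(R)-[4-(benzyloxy)phenyl][(tert-butyldimethylsilyl)oxy]methyl}-1,4-bis[2,4-bis(benzyloxy)phenyl]butane-1,4-dione | O=C(c1ccc(OCc2ccccc2)cc1OCc1ccccc1)[C@@H]([C@@H](O[Si](C)(C)C(C)(C)C)c1ccc(OCc2ccccc2)cc1)[C@H]([C@@H](O[Si](C)(C)C(C)(C)C)c1ccc(OCc2ccccc2)cc1)C(=O)c1ccc(OCc2ccccc2)cc1OCc1ccccc1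
F5 | step 5 | (2R,3R)-2,3-bis{(R)-[4-(benzyloxy)phenyl](hydroxy)methyl}-1,4-bis[2,4-bis(benzyloxy)phenyl]butane-1,4-dione | O=C(c1ccc(OCc2ccccc2)cc1OCc1ccccc1)[C@@H]([C@@H](O)c1ccc(OCc2ccccc2)cc1)[C@H]([C@@H](O)c1ccc(OCc2ccccc2)cc1)C(=O)c1ccc(OCc2ccccc2)cc1OCc1ccccc1
F6 | step 3 | methyl (E)-3-[4-(benzyloxy)phenyl]prop-2-enoate | COC(=O)/C=C/c1ccc(OCc2ccccc2)cc1
F7 | step 3 | racemic dimethyl all-trans-3,4-bis[4-(benzyloxy)phenyl]cyclobutane-1,2-dicarboxylate (one enantiomer drawn) | COC(=O)[C@@H]1[C@@H](C(=O)OC)[C@H](c2ccc(OCc3ccccc3)cc2)[C@H]1c1ccc(OCc2ccccc2)cc1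
F8 | step 3 | racemic all-trans-3,4-bis[4-(benzyloxy)phenyl]-N,N′-dimethoxy-N,N′-dimethylcyclobutane-1,2-dicarboxamide (one enantiomer drawn) | CON(C)C(=O)[C@@H]1[C@@H](C(=O)N(C)OC)[C@H](c2ccc(OCc3ccccc3)cc2)[C@H]1c1ccc(OCc2ccccc2)cc1
F9 | step 3 | 1-bromo-2,4-bis(benzyloxy)benzene | Brc1ccc(OCc2ccccc2)cc1OCc1ccccc1
F10 | step 6 | (1R,2R,4R,5R,6R,8R)-2,6-bis[4-(benzyloxy)phenyl]-4,8-bis[2,4-bis(benzyloxy)phenyl]-3,7-dioxabicyclo[3.3.0]octane | c1ccccc1COc1ccc(c(OCc2ccccc2)c1)[C@H]3[C@@H]1[C@H]([C@@H](O3)c2ccc(OCc4ccccc4)cc2)[C@H](c2ccc(OCc4ccccc4)cc2OCc2ccccc2)O[C@H]1c1ccc(OCc2ccccc2)cc1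
F11 | step 8 | (1S,2R,4R,5R,6R,8R)-4,8-bis(2,4-dihydroxyphenyl)-2,6-bis(4-hydroxyphenyl)-4-methoxy-3,7-dioxabicyclo[3.3.0]octane | CO[C@]3(c2ccc(O)cc2O)[C@@H]1[C@H]([C@@H](O3)c2ccc(O)cc2)[C@H](c2ccc(O)cc2O)O[C@H]1c1ccc(O)cc1
A1 | alternative 1 | (E)-3-(4-hydroxyphenyl)prop-2-enoic acid (p-coumaric acid) | OC(=O)/C=C/c1ccc(O)cc1
A2 | alternative 1 | 4,8-bis(4-hydroxyphenyl)-3,7-dioxabicyclo[3.3.0]octane-2,6-dione (cis-fused, both aryl groups exo, enantiomer shown) | O=C3[C@@H]1[C@H]([C@@H](O3)c2ccc(O)cc2)C(=O)O[C@H]1c1ccc(O)cc1
A3 | alternative 2 | cis-2-[2,4-bis(methanesulfonyloxy)phenyl]-3-(4-methoxyphenyl)oxirane (racemic, one enantiomer drawn) | COc1ccc(cc1)[C@H]1O[C@H]1c1ccc(OS(C)(=O)=O)cc1OS(C)(=O)=O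
A4 | alternative 2 | (R)-5-(4-methoxyphenyl)furan-2(5H)-one | O=C1C=C[C@@H](O1)c1ccc(OC)cc1
A5 | alternative 2 | 6-[2,4-bis(methanesulfonyloxy)phenyl]-4,8-bis(4-methoxyphenyl)-3,7-dioxabicyclo[3.3.0]octan-2-one (cis-fused; ring B exo, ring C endo, ring D exo) | O=C3[C@@H]1[C@H]([C@@H](O3)c2ccc(OC)cc2)[C@H](c2ccc(OS(C)(=O)=O)cc2OS(C)(=O)=O)O[C@H]1c1ccc(OC)cc1
A6 | alternative 3 | bis{[(1R,2Z)-3-(2,4-dimethoxyphenyl)-1-(4-methoxyphenyl)-3-[(trimethylsilyl)oxy]prop-2-en-1-yl]oxy}di(propan-2-yl)silane | C[Si](C)(C)O/C(c1ccc(OC)cc1OC)=C\[C@H](c1ccc(OC)cc1)O[Si](C(C)C)(C(C)C)O[C@@H](c1ccc(OC)cc1)/C=C(\O[Si](C)(C)C)c1ccc(OC)cc1OC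
A7 | alternative 3 | all-trans 5,6-bis(2,4-dimethoxybenzoyl)-4,7-bis(4-methoxyphenyl)-2,2-di(propan-2-yl)-1,3-dioxa-2-silepane (C2-symmetric) | O=C(c1ccc(OC)cc1OC)[C@H]1[C@H](c2ccc(OC)cc2)O[Si](C(C)C)(C(C)C)O[C@@H](c2ccc(OC)cc2)[C@@H]1C(=O)c1ccc(OC)cc1OC
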